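**Plan**

1. Working locants: C1 = CH–O(angeloyl), C2 = CH–O(2-methylbutanoyl), C3 = CH2, C4 = C(CH3), C5 = CH next to C6 (C=O), C7=C8(CH3), C9 = CH, C10 = CH, C11 = C(CH3)2. The retrosynthesis removes the two acyl groups and the C6 oxygen, cuts C3–C4 and C10–C5 together, then C2=C3, C1–O and C10–C11, and ends at an arene.
2. Enabling feature: with those two bonds cut, C10 is homoallylic to C4=C5 of a symmetric 2,6-dimethylcyclohexa-2,5-dienyl ring (C4–C9). C3 becomes the methylidene carbon of a 2-methylideneoxolane (temporary ring) whose ring oxygen sits on C10. One C10–O ionisation then gives both the cyclobutyl cation at C4 (ring C4–C5–C10–C9) and the enolate carbon C3 that captures it.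
3. Forward order: six-membered ring by Birch reduction, C10–C11 by reverse prenylation, oxolanone ring, C1–O, C3 by methylenation. The key step closes the four- and seven-membered rings and opens the oxolane. C6 oxidation, C2 reduction and two esterifications finish.
4. Stereochemistry: C10 from Ipc-controlled allylboration; C1 trans to C10 by lactone-enolate hydroxylation; C4, C5, C9 and ring C10 from stereospecific anti π-participation (inversion at C10 selects one diastereotopic methallyl half of the ring); C2 by hydroxyl-directed hydride delivery; the acyl stereocentre and the Z-alkene come from (S)-2-methylbutanoic anhydride and angelic acid.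

Key step: step 10

Remark: C1–C11 are the working locants of plan line 1, not systematic ones; "Ipc" is the isopinocampheyl group of the (−)-α-pinene series.

**Step 1**
Reactants: 1 2,6-dimethylbenzoic acid
Product: 2 2,6-dimethylcyclohexa-2,5-diene-1-carboxylic acid
Conditions: Li, NH3 (l), THF, −78 °C; then NH4Cl
Reagents that add atoms: none
Why: Birch reduction of a benzoic acid puts the two new sp3 centres at the ipso and para carbons, so both methyl-bearing carbons stay olefinic and the C9–C10 bond is present from the start; no stereocentre is formed.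

**Step 2**
Reactants: 2 2,6-dimethylcyclohexa-2,5-diene-1-carboxylic acid
Product: 3 (2,6-dimethylcyclohexa-2,5-dien-1-yl)methanol
Conditions: LiAlH4, THF, 0 °C to rt
Reagents that add atoms: none
Why: Hydride reduction of the carboxylate should give the primary alcohol and leave the isolated alkenes untouched.

**Step 3**
Reactants: 3 (2,6-dimethylcyclohexa-2,5-dien-1-yl)methanol
Product: 4 2,6-dimethylcyclohexa-2,5-diene-1-carbaldehyde
Conditions: Dess–Martin periodinane, pyridine, CH2Cl2, 0 °C; used at once
Reagents that add atoms: none
Why: Dess–Martin oxidation under buffered, non-enolising conditions should give the aldehyde without migration of the doubly allylic α-hydrogen.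

**Step 4**
Reactants: 4 2,6-dimethylcyclohexa-2,5-diene-1-carbaldehyde
Product: 6 (S)-1-(2,6-dimethylcyclohexa-2,5-dien-1-yl)-2,2-dimethylbut-3-en-1-ol, via borinate ester 5 (not isolated)
Conditions: (+)-Ipc2BOMe, prenylmagnesium chloride, Et2O, −78 to 0 °C; then 4, −78 °C; then NaOH, H2O2
Reagents that add atoms: prenylmagnesium chloride, CC(C)=CC[Mg]Cl, acting through prenyl-B(Ipc)2 made from it in the flask, CC(C)=CCB([C@H]1C[C@H]2C[C@@H]([C@@H]1C)C2(C)C)[C@H]1C[C@H]2C[C@@H]([C@@H]1C)C2(C)C
Why: Brown allylboration: the prenylborane reacts at its γ-carbon (C11) through a closed six-membered transition state, and the Ipc ligands of this series direct it to the Re face of the aldehyde, which should set C10 as (S).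

**Step 5**
Reactants: 6 (S)-1-(2,6-dimethylcyclohexa-2,5-dien-1-yl)-2,2-dimethylbut-3-en-1-ol
Product: 8 (S)-1-(2,6-dimethylcyclohexa-2,5-dien-1-yl)-2,2-dimethylbutane-1,4-diol, via alkylborane 7 (not isolated)
Conditions: 9-BBN, THF, 0 °C to rt; then NaOH, H2O2
Reagents that add atoms: hydrogen peroxide, OO
Why: Anti-Markovnikov hydroboration–oxidation; 9-BBN should react with the monosubstituted vinyl group much faster than with the hindered trisubstituted ring alkenes, and no stereocentre is formed.

**Step 6**
Reactants: 8 (S)-1-(2,6-dimethylcyclohexa-2,5-dien-1-yl)-2,2-dimethylbutane-1,4-diol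
Product: 10 (S)-5-(2,6-dimethylcyclohexa-2,5-dien-1-yl)-4,4-dimethyloxolan-2-one, via lactol 9 (not isolated)
Conditions: Ag2CO3 on Celite, toluene, reflux
Reagents that add atoms: none
Why: Fetizon oxidation: the primary alcohol is oxidised first, the hydroxy aldehyde closes to the five-membered lactol with the C10 hydroxyl, and the lactol is oxidised to the lactone; C10 is not touched.

**Step 7**
Reactants: 10 (S)-5-(2,6-dimethylcyclohexa-2,5-dien-1-yl)-4,4-dimethyloxolan-2-one
Product: 11 (3S,5S)-5-(2,6-dimethylcyclohexa-2,5-dien-1-yl)-3-hydroxy-4,4-dimethyloxolan-2-one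
Conditions: KN(SiMe3)2, THF, −78 °C; then 2-(phenylsulfonyl)-3-phenyloxaziridine; NH4Cl
Reagents that add atoms: 2-(phenylsulfonyl)-3-phenyloxaziridine, O=S(=O)(c1ccccc1)N1OC1c1ccccc1
Why: Enolate hydroxylation with the Davis oxaziridine: the planar lactone enolate should be attacked at C1 on the face opposite the bulky dienyl group on C10, giving the 3,5-trans hydroxy lactone.

**Step 8**
Reactants: 11 (3S,5S)-5-(2,6-dimethylcyclohexa-2,5-dien-1-yl)-3-hydroxy-4,4-dimethyloxolan-2-one
Product: 12 (3S,5S)-3-[(tert-butyldimethylsilyl)oxy]-5-(2,6-dimethylcyclohexa-2,5-dien-1-yl)-4,4-dimethyloxolan-2-one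
Conditions: TBSOTf, 2,6-lutidine, CH2Cl2, 0 °C
Reagents that add atoms: tert-butyldimethylsilyl triflate, CC(C)(C)[Si](C)(C)OS(=O)(=O)C(F)(F)F
Why: Silyl triflate silylation of the hindered secondary alcohol protects C1–O for the organometallic, Lewis-acid and oxidation steps that follow.

**Step 9**
Reactants: 12 (3S,5S)-3-[(tert-butyldimethylsilyl)oxy]-5-(2,6-dimethylcyclohexa-2,5-dien-1-yl)-4,4-dimethyloxolan-2-one
Product: 13 tert-butyl{[(3S,5S)-5-(2,6-dimethylcyclohexa-2,5-dien-1-yl)-4,4-dimethyl-2-methylideneoxolan-3-yl]oxy}dimethylsilane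
Conditions: Cp2TiMe2, toluene, 70 °C, dark
Reagents that add atoms: dimethyltitanocene Cp2TiMe2, C[Ti](C)(C1C=CC=C1)C1C=CC=C1
Why: Petasis methylenation: Cp2Ti=CH2 formed thermally converts the lactone carbonyl C2 into the exocyclic enol ether and brings in C3, under non-basic conditions that leave C1 and the 1,4-diene alone.

**Step 10**
Reactants: 13 tert-butyl{[(3S,5S)-5-(2,6-dimethylcyclohexa-2,5-dien-1-yl)-4,4-dimethyl-2-methylideneoxolan-3-yl]oxy}dimethylsilane
Product: 14 tricyclic silyloxy ketone (target skeleton with C2 ketone, C1–OTBS, C6 methylene and C7=C8)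
Conditions: Me2AlCl, 2,6-di-tert-butyl-4-methylpyridine, CH2Cl2, −78 to −20 °C
Reagents that add atoms: none
Why: Proposed new method: Me2AlCl binds the enol-ether oxygen of 13 and the C10–O bond ionises with anti participation of the C4=C5 π bond, which closes the four-membered ring C4–C5–C10–C9 as a 1-methylcyclobutyl cation while the oxygen leaves as the aluminium enolate of the C2 ketone; the enolate carbon C3, held on C10 through C2–C1–C11, then adds to C4 and closes the seven-membered ring. The closest known reaction types are the Petasis–Ferrier rearrangement and related Lewis-acid 1,3 O-to-C shifts of cyclic enol ethers (C–O cleavage to cation plus aluminium enolate, then C–C recombination), the solvolytic homoallyl-to-cyclobutyl rearrangement of 3-methylbut-3-enyl sulfonates, and the α-tert-alkylation of enol derivatives by tertiary cations. The cyclobutane closes by attack of the alkene terminus C5 on the back of C10 with the charge passing to the methyl-bearing C4, and the seven-membered ring closes in the 7-(enolendo)-exo-tet mode, whereas direct return of C3 to C10 would be a disfavoured 5-(enolendo)-exo-tet closure. C10 is inverted, so its (S) configuration decides which of the two diastereotopic methallyl halves of the ring reacts, because only that pairing puts the quaternary C11 on the face away from the new three-carbon bridge; C5 and C9 follow from the bicyclo[3.1.1] geometry and C4 from the tether, which can reach C4 only from that same face. The step needs π participation to win over a 1,2-hydride shift from the doubly allylic C9–H (which would aromatise the ring) and over proton loss from the cation; the low temperature, the non-nucleophilic medium, the hindered pyridine as proton trap and the reversibility of oxygen recapture, which funnels material to the irreversible C–C bond, are meant to secure this.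

**Step 11**
Reactants: 14 tricyclic silyloxy ketone
Product: 15 tricyclic silyloxy enedione (C6 ketone conjugated with C7=C8, C2 ketone, C1–OTBS)
Conditions: CrO3, 3,5-dimethylpyrazole, CH2Cl2, −20 °C
Reagents that add atoms: chromium trioxide, O=[Cr](=O)=O
Why: Allylic oxidation of the ring methylene C6 next to the trisubstituted alkene should give the conjugated ketone, as in the oxidation of α-pinene to verbenone; the bridgehead C9–H cannot give an enone and the C2 ketone and silyl ether are inert.

**Step 12**
Reactants: 15 tricyclic silyloxy enedione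
Product: 16 tricyclic hydroxy enedione (C1–OH, C2 ketone, C6 enone)
Conditions: HF·pyridine, THF, 0 °C to rt
Reagents that add atoms: none
Why: Fluoride cleavage of the silyl ether under mildly acidic conditions should free the C1 alcohol without α-ketol isomerisation.

**Step 13**
Reactants: 16 tricyclic hydroxy enedione
Product: 17 tricyclic trans-diol enone (C1–OH, C2–OH trans, C6 enone)
Conditions: Me4NBH(OAc)3, MeCN–AcOH, −20 °C
Reagents that add atoms: none
Why: Hydroxyl-directed reduction of the Evans–Saksena type: the C1 hydroxyl binds boron and delivers hydride to the neighbouring C2 ketone from its own face, which should give the trans diol (C2 S), while the enone, having no neighbouring hydroxyl, is not reduced.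

**Step 14**
Reactants: 17 tricyclic trans-diol enone, 18 (S)-2-methylbutanoic anhydride
Product: 19 C2 (S)-2-methylbutanoate of 17 (C1–OH free)
Conditions: Et3N, DMAP (cat.), CH2Cl2, −20 to 0 °C
Reagents that add atoms: none
Why: Acylation should be selective for the C2 hydroxyl because the C1 hydroxyl is neopentyl (next to C11), and the symmetric anhydride avoids a ketene pathway so the (S) centre of the acyl group is kept.

**Step 15**
Reactants: 19 C2 (S)-2-methylbutanoate of 17, 20 angelic acid
Product: 22 target diester, via mixed anhydride 21 (not isolated)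
Conditions: 2,4,6-trichlorobenzoyl chloride, Et3N, toluene, rt; then 19, 80 °C
Reagents that add atoms: none
Why: Yamaguchi-type esterification through the mixed anhydride, heated without a nucleophilic catalyst, is the established way to acylate hindered alcohols with angelic acid without Z-to-E isomerisation to the tiglate.

**Compound list**

1 | 2,6-dimethylbenzoic acid | Cc1cccc(C)c1C(=O)O | starting material
2 | 2,6-dimethylcyclohexa-2,5-diene-1-carboxylic acid | CC1=CCC=C(C)C1C(=O)O | intermediate
3 | (2,6-dimethylcyclohexa-2,5-dien-1-yl)methanol | CC1=CCC=C(C)C1CO | intermediate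
4 | 2,6-dimethylcyclohexa-2,5-diene-1-carbaldehyde | CC1=CCC=C(C)C1C=O | intermediate
5 | diisopinocampheylborinate of alcohol 6 (O–B(Ipc)2 on C10) | C=CC(C)(C)[C@@H](OB([C@H]1C[C@H]2C[C@@H]([C@@H]1C)C2(C)C)[C@H]1C[C@H]2C[C@@H]([C@@H]1C)C2(C)C)C1C(C)=CCC=C1C | intermediate (not isolated)
6 | (S)-1-(2,6-dimethylcyclohexa-2,5-dien-1-yl)-2,2-dimethylbut-3-en-1-ol | C=CC(C)(C)[C@@H](O)C1C(C)=CCC=C1C | intermediate
7 | hydroboration adduct of 6 (9-borabicyclo[3.3.1]nonan-9-yl on the terminal carbon and on the C10 oxygen) | C(CC(C)(C)[C@@H](OB1[C@H]2CCC[C@@H]1CCC2)C1C(C)=CCC=C1C)B1[C@H]2CCC[C@@H]1CCC2 | intermediate (not isolated)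
8 | (S)-1-(2,6-dimethylcyclohexa-2,5-dien-1-yl)-2,2-dimethylbutane-1,4-diol | OCCC(C)(C)[C@@H](O)C1C(C)=CCC=C1C | intermediate
9 | (5S)-5-(2,6-dimethylcyclohexa-2,5-dien-1-yl)-4,4-dimethyloxolan-2-ol (lactol, both anomers) | OC1CC(C)(C)[C@@H](O1)C2C(C)=CCC=C2C | intermediate (not isolated)
10 | (S)-5-(2,6-dimethylcyclohexa-2,5-dien-1-yl)-4,4-dimethyloxolan-2-one | O=C1CC(C)(C)[C@@H](O1)C2C(C)=CCC=C2C | intermediate
11 | (3S,5S)-5-(2,6-dimethylcyclohexa-2,5-dien-1-yl)-3-hydroxy-4,4-dimethyloxolan-2-one (3-OH trans to the 5-substituent) | O=C1[C@@H](O)C(C)(C)[C@@H](O1)C2C(C)=CCC=C2C | intermediate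
12 | (3S,5S)-3-[(tert-butyldimethylsilyl)oxy]-5-(2,6-dimethylcyclohexa-2,5-dien-1-yl)-4,4-dimethyloxolan-2-one | O=C1[C@@H](O[Si](C)(C)C(C)(C)C)C(C)(C)[C@@H](O1)C2C(C)=CCC=C2C | intermediate
13 | tert-butyl{[(3S,5S)-5-(2,6-dimethylcyclohexa-2,5-dien-1-yl)-4,4-dimethyl-2-methylideneoxolan-3-yl]oxy}dimethylsilane | C=C1O[C@@H](C2C(C)=CCC=C2C)C(C)(C)[C@@H]1O[Si](C)(C)C(C)(C)C | intermediate
14 | tricyclic silyloxy ketone: bicyclo[3.1.1]hept-2-ene (C5, C6H2, C7=C8(CH3), C9; one-carbon bridges C4(CH3) and C10) bridged from C4 to C10 by C3H2–C2(=O)–C1H(OTBS)–C11(CH3)2; C1 (S), ring centres as in the target | CC(C)(C)[Si](C)(C)O[C@@H]1C(=O)C[C@@]2(C)[C@@H]3CC=C(C)[C@H]2[C@@H]3C1(C)C | intermediate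
15 | tricyclic silyloxy enedione: 14 with C6 oxidised to the ketone conjugated with C7=C8 | CC(C)(C)[Si](C)(C)O[C@@H]1C(=O)C[C@@]2(C)[C@@H]3C(=O)C=C(C)[C@H]2[C@@H]3C1(C)C | intermediate
16 | tricyclic hydroxy enedione: 15 with free C1–OH | O[C@@H]1C(=O)C[C@@]2(C)[C@@H]3C(=O)C=C(C)[C@H]2[C@@H]3C1(C)C | intermediate
17 | tricyclic trans-diol enone: (1S,2S)-diol, C6 enone, ring centres as in the target | O[C@@H]1[C@@H](O)C[C@@]2(C)[C@@H]3C(=O)C=C(C)[C@H]2[C@@H]3C1(C)C | intermediate
18 | (S)-2-methylbutanoic anhydride | CC[C@H](C)C(=O)OC(=O)[C@@H](C)CC | starting material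
19 | C2 (S)-2-methylbutanoate of diol 17, C1–OH free | O[C@@H]1[C@@H](OC(=O)[C@@H](C)CC)C[C@@]2(C)[C@@H]3C(=O)C=C(C)[C@H]2[C@@H]3C1(C)C | intermediate
20 | angelic acid, (Z)-2-methylbut-2-enoic acid | C/C=C(/C)C(=O)O | starting material
21 | angelic 2,4,6-trichlorobenzoic mixed anhydride | C/C=C(/C)C(=O)OC(=O)c1c(Cl)cc(Cl)cc1Cl | intermediate (not isolated)
22 | target: C1 angelate, C2 (S)-2-methylbutanoate of the tricyclic enone (C1 S, C2 S, C4 R, C5 R, C9 R, C10 S) | C/C=C(/C)C(=O)O[C@@H]1[C@@H](OC(=O)[C@@H](C)CC)C[C@@]2(C)[C@@H]3C(=O)C=C(C)[C@H]2[C@@H]3C1(C)C | target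

**Count**

Total step count: 15. Longest linear sequence: 15 steps, from 1 to 22; 18 and 20 are bought.

**Steps most likely to fail**

Step 10. The C10–O ionisation may not be assisted by the alkene but by a 1,2-hydride shift from the doubly allylic C9–H, which would aromatise the ring. The cyclobutyl cation may also lose a proton, or be recaptured at oxygen, before the enolate carbon reaches C4.

Step 4, together with the handling of 4. Enolisation of the aldehyde at its doubly allylic α-position may lead to double-bond migration or aromatisation before the C–C bond forms, and to loss of material or facial selectivity. The fallback sets out from 3 and comes back at 6, with no new compound (F0). It is the iridium-catalysed transfer-hydrogenative reverse prenylation of the alcohol with 1,1-dimethylallene ([Ir(cod)Cl]2, the SEGPHOS enantiomer that gives the (S)-carbinol, 4-cyano-3-nitrobenzoic acid, Cs2CO3, THF). The aldehyde then exists only transiently on the metal and the C10 configuration is set by the ligand.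

Step 15. The angeloyl unit may isomerise from Z to E during activation, or acylation of the neopentyl C1 hydroxyl may stall and let the C2 acyl group migrate. The fallback sets out from 19 and comes back at 22. Esterification of 19 with 2-[bis(2,2,2-trifluoroethoxy)phosphoryl]propanoic acid (DCC, DMAP) should give the phosphonate ester F1. Still–Gennari olefination of F1 with acetaldehyde (KN(SiMe3)2, 18-crown-6, THF, −78 °C) should then build the Z-configured 2-methylbut-2-enoate on the molecule under kinetic control.

**Further compounds**

F0 | step 4 | none | none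
F1 | step 15 | C1 2-[bis(2,2,2-trifluoroethoxy)phosphoryl]propanoate of 19 (both epimers at the phosphonate carbon) | CC(C(=O)O[C@@H]1[C@@H](OC(=O)[C@@H](C)CC)C[C@@]2(C)[C@@H]3C(=O)C=C(C)[C@H]2[C@@H]3C1(C)C)P(=O)(OCC(F)(F)F)OCC(F)(F)F
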